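## Retrosynthetic overview

1. C8–CH2 bond last: the target comes from (−)-epicatechin (rings A, B and C and both flavan stereocentres bought intact) plus the ortho-quinone methide of a fully substituted acylphloroglucinol. This is the methylene bridging presumed in nature.
2. The benzene ring of the acylphloroglucinol comes from an open-chain, O-methylated tetraketide ester, closed by the C6→C1 Claisen condensation used by the polyketide synthase. OMe and C-Me are already on the chain, so their ring positions are fixed by connectivity and no selective O-methylation is needed.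
3. The tetraketide comes from a 6-sec-butyl-4-methoxy-3-methyl-2-pyrone plus methyl acetate enolate, which opens the lactone. The pyrone comes from methyl 3-methoxy-2-methylbut-2-enoate plus (S)-2-methylbutanoic acid, the source of the side-chain stereocentre.
4. Ring order: 2-pyrone (temporary), then the acylphloroglucinol benzene ring, then coupling to the preformed flavan.

Assumption: (−)-epicatechin (2R,3R) and (S)-2-methylbutanoic acid (≥98% ee) are bought as single enantiomers; the enol ether of step 1 may be used as an E/Z mixture (drawn E).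

## Route

Step 1
Reactants: 1 methyl 2-methyl-3-oxobutanoate
Product: 3 methyl (2E)-3-methoxy-2-methylbut-2-enoate, via dimethyl ketal 2 (not isolated)
Conditions: HC(OMe)3 (1.3 equiv), H2SO4 (cat.), MeOH, 23 °C, 24 h; then TsOH (cat.), distil at 130–150 °C
Reagents that add atoms: trimethyl orthoformate COC(OC)OC
Why: Acid-catalysed ketalisation with the orthoformate, then thermal loss of MeOH from the ketal, gives the conjugated enol ether (enol ether formation); both alkene isomers give the same dienolate in step 2.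

Step 2
Reactants: 3 methyl (2E)-3-methoxy-2-methylbut-2-enoate; 4 (2S)-2-methylbutanoic acid
Product: 7 pyrone 6-[(2S)-butan-2-yl]-4-methoxy-3-methyl-2H-pyran-2-one, via acyl imidazolide 5 (not isolated), via keto ester 6 (not isolated)
Conditions: 4, CDI (1.05 equiv), THF, 23 °C, 1 h; add to 3 (3.2 equiv) + LiN(iPr)2 (3.2 equiv), THF, −78 → −20 °C; AcOH quench, aqueous work-up; crude 6, DBU (0.3 equiv), PhMe, 60 °C
Reagents that add atoms: none
Why: The lithium dienolate of 3 is acylated at its γ-carbon by 5 (vinylogous Claisen condensation, the α-carbon being blocked by methyl), 6 is at once deprotonated at C4, which shields the ketone and the adjacent stereocentre, and DBU closes the enol oxygen onto the ester (lactonisation, loss of MeOH) to the 2-pyrone; no new stereocentre.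

Step 3
Reactants: 7 pyrone 6-[(2S)-butan-2-yl]-4-methoxy-3-methyl-2H-pyran-2-one; 8 methyl acetate
Product: 10 acylphloroglucinol (2S)-1-(4,6-dihydroxy-2-methoxy-3-methylphenyl)-2-methylbutan-1-one, via open-chain tetraketide 9 (not isolated)
Conditions: 8 (3.5 equiv), LiN(iPr)2 (3.4 equiv), THF, −78 °C; add 7, −78 → −30 °C, 2 h; then Mg(OMe)2 (3 equiv), MeOH, 23 → 60 °C, 3 h; 1 M HCl
Reagents that add atoms: none
Why: Proposed new method: the hard lithium ester enolate adds 1,2 to the lactone carbonyl of 7 (C4 and C6 are shielded by methyl and sec-butyl), the adduct collapses by expelling the ring oxygen as the C7 enolate, and this leaves tetraketide 9 with C3 and C6 already cis on the C4=C5 enol ether; under Mg(OMe)2/MeOH the C6 carbanion attacks the C1 ester (intramolecular Claisen condensation, the ring closure of acylphloroglucinol biosynthesis) and the trione tautomerises to the arene, so OMe can only end up ortho to the acyl group and next to the C-methyl; the competing C2→C7 aldol to a resorcylate is hindered by the sec-butyl ketone and reversible, whereas Claisen closure with aromatisation is not; the stereocentre is preserved because at −78 °C addition should outrun removal of the tertiary allylic C–H and after ring opening the neighbouring ketone is enolised towards C6; closest known reaction types are alkoxide opening of 2-pyrones at the lactone carbonyl, lactone opening by lithium ester enolates, and base-mediated Claisen cyclisation of 3,5,7-triketo esters to acylphloroglucinols.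

Step 4
Reactants: 10 acylphloroglucinol (2S)-1-(4,6-dihydroxy-2-methoxy-3-methylphenyl)-2-methylbutan-1-one; 11 (−)-epicatechin
Product: 14 target (2S)-1-[3-{[(2R,3R)-2-(3,4-dihydroxyphenyl)-3,5,7-trihydroxy-3,4-dihydro-2H-chromen-8-yl]methyl}-2,4-dihydroxy-6-methoxy-5-methylphenyl]-2-methylbutan-1-one, via Mannich base 12 (not isolated), via quinone methide 13 (not isolated)
Conditions: 10, CH2(NMe2)2 (1.1 equiv), 1,4-dioxane, 23 → 50 °C, 2 h; evaporate; then 11 (4 equiv), AcOH/1,4-dioxane 1:4, 80 °C, Ar, 3 h; RP-HPLC (C18)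
Reagents that add atoms: bis(dimethylamino)methane CN(C)CN(C)C
Why: Mannich reaction at the only free ring carbon of 10 gives 12, which loses dimethylamine in warm AcOH to ortho-quinone methide 13, and conjugate (Friedel–Crafts type) addition of ring A of epicatechin, preferentially at C8, with rearomatisation gives the methylene bridge as in the presumed biosynthesis; no stereocentre is formed or touched (acidic medium, so flavan C2 does not epimerise) and the minor C6 isomer is removed by HPLC.

## Compound list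

1 | methyl 2-methyl-3-oxobutanoate (racemic) | CC(=O)C(C)C(=O)OC | starting material
2 | methyl 3,3-dimethoxy-2-methylbutanoate (racemic) | CC(OC)(OC)C(C)C(=O)OC | intermediate
3 | methyl (2E)-3-methoxy-2-methylbut-2-enoate | C/C(OC)=C(C)\C(=O)OC | intermediate
4 | (2S)-2-methylbutanoic acid | CC[C@H](C)C(=O)O | starting material
5 | (2S)-1-(1H-imidazol-1-yl)-2-methylbutan-1-one | CC[C@H](C)C(=O)n1ccnc1 | intermediate
6 | methyl (2E,6S)-3-methoxy-2,6-dimethyl-5-oxooct-2-enoate | CC[C@H](C)C(=O)C/C(OC)=C(C)\C(=O)OC | intermediate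
7 | 6-[(2S)-butan-2-yl]-4-methoxy-3-methyl-2H-pyran-2-one | CC[C@H](C)C1=CC(OC)=C(C)C(=O)O1 | intermediate
8 | methyl acetate | CC(=O)OC | starting material
9 | methyl (4E,8S)-5-methoxy-4,8-dimethyl-3,7-dioxodec-4-enoate | CC[C@H](C)C(=O)C/C(OC)=C(C)\C(=O)CC(=O)OC | intermediate
10 | (2S)-1-(4,6-dihydroxy-2-methoxy-3-methylphenyl)-2-methylbutan-1-one | CC[C@H](C)C(=O)c1c(O)cc(O)c(C)c1OC | intermediate
11 | (−)-epicatechin, (2R,3R)-2-(3,4-dihydroxyphenyl)-3,4-dihydro-2H-chromene-3,5,7-triol | O[C@@H]1Cc2c(O)cc(O)cc2O[C@@H]1c1ccc(O)c(O)c1 | starting material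
12 | (2S)-1-{3-[(dimethylamino)methyl]-2,4-dihydroxy-6-methoxy-5-methylphenyl}-2-methylbutan-1-one | CC[C@H](C)C(=O)c1c(O)c(CN(C)C)c(O)c(C)c1OC | intermediate
13 | 5-hydroxy-3-methoxy-2-methyl-6-methylidene-4-[(2S)-2-methylbutanoyl]cyclohexa-2,4-dien-1-one | CC[C@H](C)C(=O)C1=C(O)C(=C)C(=O)C(C)=C1OC | intermediate
14 | (2S)-1-[3-{[(2R,3R)-2-(3,4-dihydroxyphenyl)-3,5,7-trihydroxy-3,4-dihydro-2H-chromen-8-yl]methyl}-2,4-dihydroxy-6-methoxy-5-methylphenyl]-2-methylbutan-1-one (CNP0299940.3) | CC[C@H](C)C(=O)c1c(O)c(Cc2c(O)cc(O)c3c2O[C@H](c2ccc(O)c(O)c2)[C@H](O)C3)c(O)c(C)c1OC | target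

## Step count and risks

Total step count: 4. Longest linear sequence: 4 (1 → 3 → 7 → 10 → 14).

**Step 3 (highest risk).** The ester enolate may deprotonate 7 at the sec-butyl C–H (erosion of ee), displace the 4-OMe group, or the opened chain may close by aldol to a resorcylate. Check ee of 10 by chiral HPLC. The fallback sets out from 6 and comes back at 10. Step 2 is stopped before the DBU stage and (E)-keto ester 6 is purified. It is C-acetylated at C4 by soft enolisation (MgBr2·OEt2, iPr2NEt, AcCl, CH2Cl2, 0 °C) to give methyl (2E,6S)-4-acetyl-3-methoxy-2,6-dimethyl-5-oxooct-2-enoate F3. LiN(iPr)2 (2.2 equiv, THF, −78 → 0 °C) then forms the β-diketone dianion at the acetyl methyl group, the less substituted α-carbon, so the stereocentre is untouched. This carbanion closes onto the ester (Dieckmann-type Claisen condensation) and the product tautomerises to 10. The ring is thus closed through the other acetate carbon and nothing has to add to a pyrone.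

**Step 4.** The C8:C6 ratio on epicatechin may be poor (I expect roughly 2–3:1 in favour of C8), and bis-alkylation or self-trapping of 13 may compete. Confirm C8 attachment by HMBC. The fallback sets out from 11 and 10 and comes back at 14, with the regiochemistry fixed by a halogen handle:
- BnBr, K2CO3, DMF gives (2R,3R)-5,7-bis(benzyloxy)-2-[3,4-bis(benzyloxy)phenyl]-3,4-dihydro-2H-chromen-3-ol F4.
- NBS, CH2Cl2, −78 °C brominates only C8 to give (2R,3R)-5,7-bis(benzyloxy)-2-[3,4-bis(benzyloxy)phenyl]-8-bromo-3,4-dihydro-2H-chromen-3-ol F5.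
- n-BuLi (2.2 equiv), THF, −78 °C, then gaseous CH2O gives (2R,3R)-5,7-bis(benzyloxy)-2-[3,4-bis(benzyloxy)phenyl]-8-(hydroxymethyl)-3,4-dihydro-2H-chromen-3-ol F6.
- TsOH (10 mol%), CH2Cl2, 0 °C with 10 ionises F6 to the trialkoxybenzyl cation, which alkylates the only free ring carbon of 10 to give (2S)-1-[3-({(2R,3R)-5,7-bis(benzyloxy)-2-[3,4-bis(benzyloxy)phenyl]-3-hydroxy-3,4-dihydro-2H-chromen-8-yl}methyl)-2,4-dihydroxy-6-methoxy-5-methylphenyl]-2-methylbutan-1-one F7.
- H2 (1 atm), Pd/C, EtOAc/MeOH, 23 °C removes the benzyl groups to give 14.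

**Step 2.** γ-Acylation of the dienolate or lactonisation of 6 may be inefficient (α-attack, O-acylation, wrong alkene geometry). The fallback sets out from 1 and 5 (made from 4 as in step 2) and comes back at 7. The dianion of 1 (NaH, then n-BuLi, THF, 0 °C) is acylated at its terminal carbon by 5 to give methyl (6S)-2,6-dimethyl-3,5-dioxooctanoate F1. DBU in PhMe at 110 °C lactonises it to 6-[(2S)-butan-2-yl]-4-hydroxy-3-methyl-2H-pyran-2-one F2. Me2SO4, K2CO3, acetone, 56 °C methylates the 4-OH to give 7.

## Further compounds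

F1 | step 2 | methyl (6S)-2,6-dimethyl-3,5-dioxooctanoate | CC[C@H](C)C(=O)CC(=O)C(C)C(=O)OC
F2 | step 2 | 6-[(2S)-butan-2-yl]-4-hydroxy-3-methyl-2H-pyran-2-one | CC[C@H](C)C1=CC(O)=C(C)C(=O)O1
F3 | step 3 | methyl (2E,6S)-4-acetyl-3-methoxy-2,6-dimethyl-5-oxooct-2-enoate | CC[C@H](C)C(=O)C(C(C)=O)/C(OC)=C(C)\C(=O)OC
F4 | step 4 | (2R,3R)-5,7-bis(benzyloxy)-2-[3,4-bis(benzyloxy)phenyl]-3,4-dihydro-2H-chromen-3-ol | O[C@@H]1Cc2c(OCc3ccccc3)cc(OCc3ccccc3)cc2O[C@@H]1c1ccc(OCc2ccccc2)c(OCc2ccccc2)c1
F5 | step 4 | (2R,3R)-5,7-bis(benzyloxy)-2-[3,4-bis(benzyloxy)phenyl]-8-bromo-3,4-dihydro-2H-chromen-3-ol | O[C@@H]1Cc2c(OCc3ccccc3)cc(OCc3ccccc3)c(Br)c2O[C@@H]1c1ccc(OCc2ccccc2)c(OCc2ccccc2)c1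
F6 | step 4 | (2R,3R)-5,7-bis(benzyloxy)-2-[3,4-bis(benzyloxy)phenyl]-8-(hydroxymethyl)-3,4-dihydro-2H-chromen-3-ol | O[C@@H]1Cc2c(OCc3ccccc3)cc(OCc3ccccc3)c(CO)c2O[C@@H]1c1ccc(OCc2ccccc2)c(OCc2ccccc2)c1
F7 | step 4 | (2S)-1-[3-({(2R,3R)-5,7-bis(benzyloxy)-2-[3,4-bis(benzyloxy)phenyl]-3-hydroxy-3,4-dihydro-2H-chromen-8-yl}methyl)-2,4-dihydroxy-6-methoxy-5-methylphenyl]-2-methylbutan-1-one | CC[C@H](C)C(=O)c1c(O)c(Cc2c(OCc4ccccc4)cc(OCc4ccccc4)c3c2O[C@H](c2ccc(OCc4ccccc4)c(OCc4ccccc4)c2)[C@H](O)C3)c(O)c(C)c1OC
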